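One millimolar of electrophile charged has to stand somewhere at every hour, so I kept my books on electrophile, the limiting reagent, with 20 mM charged against 50.0 mM of nucleophile.

| flask | electrophile | nucleophile | gas | temperature | remark | time |
|---|---|---|---|---|---|---|
| gamma | 20 mM | 50 mM | 6.4 mM (held) | 25 °C | the very flask that is asked about, followed so far |  |
| theta | 20 mM | 50 mM | 6.4 mM (held) | 10 °C | run made earlier |  |
| flask | 20 mM | 50.0 mM | 6.4 mM (held) | 25 °C |  | 20 h |

| gamma: time / h | gamma: target / % | theta: time / h | theta: target / % |
|---|---|---|---|
| 2.50 | 30.0 | 5.00 | 26.8 |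
| 8.00 | 38.1 | 15.0 | 44.8 |
| 12.0 | 40.3 | 25.0 | 50.3 |
| 20.0 | 42.8 | 40.0 | 52.4 |

(standard deviation of a reading: 1 percentage point)

- maple: at 20 h raise the temperature by 25 K, then wait 6.0 h
- larch: at 20 h add electrophile, 50.0 % of the amount charged, then wait 6.0 h
- alder: change nothing and wait 6.0 h more
- ash: at 20 h add nucleophile, 100 % of the amount charged, then wait 6.0 h

- target, in percent of the electrophile first charged, at 20 h
- what to do for the largest gain in target; "none" if nothing gains more than 2 percentage points (maple / larch / alder / ash / none)
- target present, in percent of the electrophile first charged, after larch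
- target present, in percent of the electrophile first charged, after alder

- the volume of additions can be left aside
- the numbers in the tables scatter with a standard deviation of 1 percentage point
- at the start none of the gas is in solution

1. At 20.0 h the gamma flask read 42.8 % target, and I took that reading for "now". By the balance, 57.2 % of the charge stood elsewhere.

2. I assumed that the target step is first order in [nucleophile] and that the other route does not use nucleophile. The ratio of target to elsewhere then equals [nucleophile] over one constant, the even-split nucleophile: the [nucleophile] at which target and elsewhere take equal shares. On the charged [nucleophile], the gamma reading gave 66.8 mM.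

3. The last theta reading gave 45.4 mM at 10 °C, lower than gamma, but it was read at 40.0 h against 20.0 h, so two settings differed and I gave the gap no cause.

4. Fresh electrophile in larch, split at 66.8 mM, gave me 21 percentage points eventually, so 63.8 %, with no allowance for the 6.0 h limit. The balance did not tell whether the 57.2 % was lost or could come back. I took it as lost and chose larch.

5. The forecast gave 42.7 % (41.8 % to 43.6 %), larch as best, 58 % after larch (51 % to 64 %), below my figure, and 44 % after alder (43 % to 45.3 %). Its ground: “Heating should therefore not help, and with a plateau this low, little electrophile is likely to remain.”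

6. The flask gave 43.9 %, 60.3 % after larch and 46.6 % after alder, but the best option was maple, gaining 41 points against 16 points for larch.

    electrophile + nucleophile → acid set free + target (k = 0.110 M⁻¹ min⁻¹, Ea = 64.0 kJ mol⁻¹)
    nucleophile + acid set free ⇌ protonated nucleophile, settled at all times (K = 84000 M⁻¹, ΔH = −18.0 kJ mol⁻¹)
    acid set free + free base ⇌ salt of the base (K = 7.80 × 10⁶ M⁻¹, k = 1.40 M⁻¹ min⁻¹, Ea = 54.0 kJ mol⁻¹, ΔH = −27.0 kJ mol⁻¹)
    acid set free + target → side product (k = 0.990 M⁻¹ min⁻¹, Ea = 61.0 kJ mol⁻¹)
    electrophile ⇌ dormant form (K = 17.0, k = 0.00900 min⁻¹, Ea = 104 kJ mol⁻¹, ΔH = −57.0 kJ mol⁻¹)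
    gas ⇌ free base, rate k6*(csat - [free base]) (kL = 0.270 min⁻¹)
    (constants at 25 °C)

My 66.8 mM had booked elsewhere as lost; at 20.0 h the flask held, beside 43.9 % target, 53.7 % as dormant form, 2.28 % as electrophile and 0.115 % as side product. Until 10.0 h electrophile fell to 2.49 % while target reached 38.7 % and dormant form 58.8 %. From then to 20.0 h electrophile stayed near 2.28 %, dormant form fell to 53.7 % and target rose to 43.9 %.

On the neighbour flask with 85 mM of nucleophile, 66.8 mM gives 56.0 % target. The computed flask gave 59.0 %.

(The runs are simulated from invented constants, noise included.)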